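The furofuran core is traced back to a donor–acceptor cyclopropane. In the tetrahydrofuran ring that carries the guaiacyl group (O7–C8–C1–C5–C6 of the 3,7-dioxabicyclo[3.3.0]octane), the benzylic carbon C6 and C1 are 1,3-related as cation and enolate sites. This ring is therefore grown from the cyclopropane C1–C5–C6 of an enantioenriched 3-aryl-1,2-bis(hydroxymethyl)cyclopropane-1-carboxylate: a Lewis acid opens the C1–C6 bond, the hydroxymethyl group on C1 inserts its CH2–O unit, and lactonisation closes the second ring in the same operation, fixing C1 and C6 relative to C5. The syringyl group is then added to the lactone, and the erythro glycerol ether is built on its phenol oxygen by auxiliary-controlled aldol reaction and carbinol inversion.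

Key step: step 4

Remark on numbering: the core is numbered as 3,7-dioxabicyclo[3.3.0]octane (C1, C2, O3, C4, C5, C6, O7, C8); "ArO" in the names of 18 and 20–23 is the phenoxy group of 16.
Assumption: 13 and 14 form as both epimers at the carbinol carbon, drawn without configuration because step 7 ionises this centre; 8 is drawn as the C3 epimer that lactonises; 1, 3, 10, 17 and 19 are taken as commercial.

Step 1
Reactants: 1 coniferaldehyde, (E)-3-(4-hydroxy-3-methoxyphenyl)prop-2-enal
Product: 2 (E)-3-[3-methoxy-4-(triisopropylsilyloxy)phenyl]prop-2-enal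
Conditions: TIPSCl, imidazole, DMF, rt
Reagents that add atoms: chlorotriisopropylsilane, CC(C)[Si](Cl)(C(C)C)C(C)C
Why: Imidazole-promoted silylation of the phenol should be clean, and the bulky aryl silyl ether is expected to survive borohydride, base and Lewis acid while keeping the aryl ring a strong donor for step 4.

Step 2
Reactants: 2 (E)-3-[3-methoxy-4-(triisopropylsilyloxy)phenyl]prop-2-enal; 3 diethyl bromomalonate
Product: 4 diethyl (2R,3S)-2-formyl-3-[3-methoxy-4-(triisopropylsilyloxy)phenyl]cyclopropane-1,1-dicarboxylate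
Conditions: (S)-2-[diphenyl(trimethylsilyloxy)methyl]pyrrolidine (20 mol%), 2,6-lutidine, CH2Cl2, 0 °C → rt
Reagents that add atoms: none
Why: Organocatalytic Michael-initiated ring closure: bromomalonate should add to the β-carbon of the E-iminium ion on the face away from the diphenyl(silyloxy)methyl group and the resulting enamine displaces bromide (3-exo-tet), so both ring stereocentres (trans, 2R,3S) are set by the catalyst.

Step 3
Reactants: 4 diethyl (2R,3S)-2-formyl-3-[3-methoxy-4-(triisopropylsilyloxy)phenyl]cyclopropane-1,1-dicarboxylate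
Product: 7 ethyl (1R,2R,3S)-1,2-bis(hydroxymethyl)-3-[3-methoxy-4-(triisopropylsilyloxy)phenyl]cyclopropane-1-carboxylate, via hydroxymethyl diester 5 (not isolated), via lactone ester 6 (not isolated)
Conditions: NaBH4 (excess), EtOH, 0 °C → rt
Reagents that add atoms: none
Why: Chemoselective borohydride reduction: the aldehyde is reduced first, the alkoxide lactonises onto the cis ester, and the activated lactone is then reduced while the hindered trans ester should survive, so the two esters are told apart by their position relative to the hydroxymethyl group and no stereocentre is touched.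

Step 4
Reactants: 7 ethyl (1R,2R,3S)-1,2-bis(hydroxymethyl)-3-[3-methoxy-4-(triisopropylsilyloxy)phenyl]cyclopropane-1-carboxylate
Product: 9 (1R,5R,6S)-6-[3-methoxy-4-(triisopropylsilyloxy)phenyl]-3,7-dioxabicyclo[3.3.0]octan-2-one, via oxolane hydroxy ester 8 (not isolated)
Conditions: Sc(OTf)3 (10 mol%), 4 Å MS, ClCH2CH2Cl, 40 °C; then DBU (0.3 equiv), rt
Reagents that add atoms: none
Why: Proposed new method: Sc(OTf)3 should bind the β-hydroxy ester of 7 as a chelate, as it binds a malonate, and heterolyse the cyclopropane bond between the ester-bearing and the aryl-bearing carbon to a benzylic cation (stabilised by the para-silyloxy group) and an ester enolate, whereupon the hydroxymethyl oxygen on the enolate carbon captures the cation, so that the three-membered ring C1–C5–C6 (numbering of 9) grows by the CH2–O unit into the oxolane ring O7–C8–C1–C5–C6. The closest known reaction types are the Cloke–Wilson rearrangement of aryl cyclopropyl ketones to dihydrofurans and the Lewis-acid-catalysed opening of 2-arylcyclopropane-1,1-diesters by oxygen nucleophiles, from which the step differs in that an sp3 hydroxyl group on the acceptor carbon is the internal nucleophile. Both rings close in the 5-exo-trig mode, the ether ring by attack of oxygen on the cationic benzylic carbon and the lactone ring by attack of the C5 hydroxymethyl group on the ester carbonyl with loss of ethanol. C5 is carried over from 7 and fixes the absolute configuration; C6 is set by the substrate, the aryl group taking the position trans to the C5 substituent (convex face) in a ring closure that is reversible under the Lewis acid; C1 is set when the enolate is protonated, and since only the cis-fused lactone can form and C1–H is epimerised by DBU, both C1 epimers of 8 should converge on 9. The step needs capture of the cation by the C1 hydroxymethyl oxygen: the other hydroxyl group could only close an oxetane, and capture by the ester carbonyl oxygen gives a dialkoxycarbenium ion that has no water to hydrolyse it and should revert.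

Step 5
Reactants: 10 4-bromo-2,6-dimethoxyphenol
Product: 11 2-(benzyloxy)-5-bromo-1,3-dimethoxybenzene
Conditions: BnBr, K2CO3, DMF, rt
Reagents that add atoms: benzyl bromide, BrCc1ccccc1
Why: Williamson ether synthesis on the phenoxide; the benzyl ether tolerates aryllithium formation and is removable later by hydrogenolysis without touching the silyl ether.

Step 6
Reactants: 11 2-(benzyloxy)-5-bromo-1,3-dimethoxybenzene; 9 (1R,5R,6S)-6-[3-methoxy-4-(triisopropylsilyloxy)phenyl]-3,7-dioxabicyclo[3.3.0]octan-2-one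
Product: 14 [4-(benzyloxy)-3,5-dimethoxyphenyl]{(3R,4R,5S)-4-(hydroxymethyl)-5-[3-methoxy-4-(triisopropylsilyloxy)phenyl]oxolan-3-yl}methanol (both carbinol epimers), via aryllithium 12 (not isolated), via hydroxy ketone 13 (not isolated)
Conditions: n-BuLi, THF, −78 °C; then 9, −78 °C; then MeOH, NaBH4, −78 → 0 °C
Reagents that add atoms: none
Why: Bromine–lithium exchange followed by a single addition of the aryllithium to the lactone carbonyl (the tetrahedral lithium alkoxide resists a second addition at −78 °C) and borohydride reduction of the ketone released on protonation; the ring stereocentres are untouched and the carbinol configuration does not matter.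

Step 7
Reactants: 14 [4-(benzyloxy)-3,5-dimethoxyphenyl]{(3R,4R,5S)-4-(hydroxymethyl)-5-[3-methoxy-4-(triisopropylsilyloxy)phenyl]oxolan-3-yl}methanol
Product: 15 (1R,2S,5R,6S)-2-[4-(benzyloxy)-3,5-dimethoxyphenyl]-6-[3-methoxy-4-(triisopropylsilyloxy)phenyl]-3,7-dioxabicyclo[3.3.0]octane
Conditions: camphorsulfonic acid (10 mol%), CH2Cl2, 0 °C
Reagents that add atoms: none
Why: Acid-catalysed SN1 etherification: the benzylic alcohol ionises to a cation stabilised by the trialkoxyphenyl ring and the cis hydroxymethyl group closes the second oxolane ring (5-exo-trig) through the transition state that keeps the aryl group away from the first ring, which should set C2 as S (aryl on the convex face) from either carbinol epimer.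

Step 8
Reactants: 15 (1R,2S,5R,6S)-2-[4-(benzyloxy)-3,5-dimethoxyphenyl]-6-[3-methoxy-4-(triisopropylsilyloxy)phenyl]-3,7-dioxabicyclo[3.3.0]octane
Product: 16 2,6-dimethoxy-4-{(1R,2S,5R,6S)-6-[3-methoxy-4-(triisopropylsilyloxy)phenyl]-3,7-dioxabicyclo[3.3.0]octan-2-yl}phenol
Conditions: H2 (1 atm), Pd/C, EtOAc, rt
Reagents that add atoms: none
Why: Hydrogenolysis of the aryl benzyl ether under neutral conditions should be much faster than cleavage of the ring benzylic C–O bonds, and the aryl silyl ether is inert.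

Step 9
Reactants: 16 2,6-dimethoxy-4-{(1R,2S,5R,6S)-6-[3-methoxy-4-(triisopropylsilyloxy)phenyl]-3,7-dioxabicyclo[3.3.0]octan-2-yl}phenol; 17 (S)-4-benzyl-3-(bromoacetyl)oxazolidin-2-one
Product: 18 (S)-4-benzyl-3-[(ArO)acetyl]oxazolidin-2-one
Conditions: K2CO3, acetone, rt
Reagents that add atoms: none
Why: Williamson ether synthesis: the phenoxide displaces bromide at the activated α-carbon of the imide (SN2), and the aryl silyl ether should survive carbonate in an aprotic solvent.

Step 10
Reactants: 18 (S)-4-benzyl-3-[(ArO)acetyl]oxazolidin-2-one; 19 4-(tert-butyldimethylsilyloxy)-3-methoxybenzaldehyde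
Product: 20 (S)-4-benzyl-3-{(2S,3R)-2-(ArO)-3-[4-(tert-butyldimethylsilyloxy)-3-methoxyphenyl]-3-hydroxypropanoyl}oxazolidin-2-one
Conditions: Bu2BOTf, iPr2NEt, CH2Cl2, −78 → 0 °C; 19, −78 → 0 °C; then pH 7 buffer, MeOH, H2O2, 0 °C
Reagents that add atoms: none
Why: Evans syn-aldol reaction: the Z boron enolate reacts through a closed chair transition state on the face away from the benzyl group of the auxiliary, which should set the aryloxy carbon (the 2R centre of the final diol) and give the syn (threo) carbinol.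

Step 11
Reactants: 20 (S)-4-benzyl-3-{(2S,3R)-2-(ArO)-3-[4-(tert-butyldimethylsilyloxy)-3-methoxyphenyl]-3-hydroxypropanoyl}oxazolidin-2-one
Product: 21 (1R,2R)-2-(ArO)-1-[4-(tert-butyldimethylsilyloxy)-3-methoxyphenyl]propane-1,3-diol (threo)
Conditions: LiBH4, MeOH (1 equiv), THF, 0 °C
Reagents that add atoms: none
Why: Reductive cleavage of the N-acyloxazolidinone by LiBH4 gives the primary alcohol and releases the auxiliary; no stereocentre is touched and both aryl silyl ethers are stable.

Step 12
Reactants: 21 (1R,2R)-2-(ArO)-1-[4-(tert-butyldimethylsilyloxy)-3-methoxyphenyl]propane-1,3-diol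
Product: 22 (1S,2R)-2-(ArO)-1-[4-(tert-butyldimethylsilyloxy)-3-methoxyphenyl]propane-1,3-diyl bis(4-nitrobenzoate)
Conditions: PPh3, DIAD, 4-nitrobenzoic acid (3 equiv each), THF, 0 °C → rt
Reagents that add atoms: 4-nitrobenzoic acid, O=C(O)c1ccc(cc1)[N+](=O)[O-]
Why: Double Mitsunobu reaction: the primary alcohol is esterified and the secondary benzylic alcohol is displaced by the carboxylate with inversion (SN2 on the alkoxyphosphonium ion), which should turn the threo into the erythro (1S,2R) arrangement.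

Step 13
Reactants: 22 (1S,2R)-2-(ArO)-1-[4-(tert-butyldimethylsilyloxy)-3-methoxyphenyl]propane-1,3-diyl bis(4-nitrobenzoate)
Product: 23 (1S,2R)-2-(ArO)-1-[4-(tert-butyldimethylsilyloxy)-3-methoxyphenyl]propane-1,3-diol (erythro)
Conditions: LiBH4, THF, 0 °C → rt
Reagents that add atoms: none
Why: Reductive cleavage of both 4-nitrobenzoates leaves the aryl silyl ethers in place, so the para phenol is never free while the benzylic ester is present and no quinone methide can form; the C–O bonds at the stereocentres are not broken.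

Step 14
Reactants: 23 (1S,2R)-2-(ArO)-1-[4-(tert-butyldimethylsilyloxy)-3-methoxyphenyl]propane-1,3-diol
Product: 24 Hedyotol C, (1S,2R)-2-{4-[(1R,2S,5R,6S)-6-(4-hydroxy-3-methoxyphenyl)-3,7-dioxabicyclo[3.3.0]octan-2-yl]-2,6-dimethoxyphenoxy}-1-(4-hydroxy-3-methoxyphenyl)propane-1,3-diol
Conditions: TBAF, AcOH, THF, 0 °C
Reagents that add atoms: none
Why: Buffered fluoride desilylation should remove both aryl silyl ethers without base- or acid-induced ionisation of the benzylic ethers or of the benzylic alcohol.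

Compound list
1 | coniferaldehyde, (E)-3-(4-hydroxy-3-methoxyphenyl)prop-2-enal | COc1cc(/C=C/C=O)ccc1O | starting material
2 | (E)-3-[3-methoxy-4-(triisopropylsilyloxy)phenyl]prop-2-enal | COc1cc(/C=C/C=O)ccc1O[Si](C(C)C)(C(C)C)C(C)C | intermediate
3 | diethyl bromomalonate | CCOC(=O)C(Br)C(=O)OCC | starting material
4 | diethyl (2R,3S)-2-formyl-3-[3-methoxy-4-(triisopropylsilyloxy)phenyl]cyclopropane-1,1-dicarboxylate | O=C[C@@H]1[C@@H](c2ccc(O[Si](C(C)C)(C(C)C)C(C)C)c(OC)c2)C1(C(=O)OCC)C(=O)OCC | intermediate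
5 | diethyl (2R,3S)-2-(hydroxymethyl)-3-[3-methoxy-4-(triisopropylsilyloxy)phenyl]cyclopropane-1,1-dicarboxylate (not isolated) | OC[C@@H]1[C@@H](c2ccc(O[Si](C(C)C)(C(C)C)C(C)C)c(OC)c2)C1(C(=O)OCC)C(=O)OCC | intermediate
6 | ethyl (1S,5R,6S)-6-[3-methoxy-4-(triisopropylsilyloxy)phenyl]-2-oxo-3-oxabicyclo[3.1.0]hexane-1-carboxylate (not isolated) | CCOC(=O)[C@@]12C(=O)OC[C@@H]1[C@H]2c1ccc(O[Si](C(C)C)(C(C)C)C(C)C)c(OC)c1 | intermediate
7 | ethyl (1R,2R,3S)-1,2-bis(hydroxymethyl)-3-[3-methoxy-4-(triisopropylsilyloxy)phenyl]cyclopropane-1-carboxylate | CCOC(=O)[C@@]1(CO)[C@H](CO)[C@H]1c1ccc(O[Si](C(C)C)(C(C)C)C(C)C)c(OC)c1 | intermediate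
8 | ethyl (3R,4R,5S)-4-(hydroxymethyl)-5-[3-methoxy-4-(triisopropylsilyloxy)phenyl]oxolane-3-carboxylate (not isolated) | CCOC(=O)[C@H]1CO[C@H](c2ccc(O[Si](C(C)C)(C(C)C)C(C)C)c(OC)c2)[C@H]1CO | intermediate
9 | (1R,5R,6S)-6-[3-methoxy-4-(triisopropylsilyloxy)phenyl]-3,7-dioxabicyclo[3.3.0]octan-2-one | O=C1OC[C@H]2[C@@H]1CO[C@@H]2c1ccc(O[Si](C(C)C)(C(C)C)C(C)C)c(OC)c1 | intermediate
10 | 4-bromo-2,6-dimethoxyphenol | COc1cc(Br)cc(OC)c1O | starting material
11 | 2-(benzyloxy)-5-bromo-1,3-dimethoxybenzene | COc1cc(Br)cc(OC)c1OCc1ccccc1 | intermediate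
12 | [4-(benzyloxy)-3,5-dimethoxyphenyl]lithium (not isolated) | [Li]c1cc(OC)c(OCc2ccccc2)c(OC)c1 | intermediate
13 | [4-(benzyloxy)-3,5-dimethoxyphenyl]{(3R,4R,5S)-4-(hydroxymethyl)-5-[3-methoxy-4-(triisopropylsilyloxy)phenyl]oxolan-3-yl}methanone, open form of the hemiketal (not isolated) | OC[C@@H]1[C@@H](c2ccc(O[Si](C(C)C)(C(C)C)C(C)C)c(OC)c2)OC[C@@H]1C(=O)c1cc(OC)c(OCc2ccccc2)c(OC)c1 | intermediate
14 | [4-(benzyloxy)-3,5-dimethoxyphenyl]{(3R,4R,5S)-4-(hydroxymethyl)-5-[3-methoxy-4-(triisopropylsilyloxy)phenyl]oxolan-3-yl}methanol, both carbinol epimers | OC[C@@H]1[C@@H](c2ccc(O[Si](C(C)C)(C(C)C)C(C)C)c(OC)c2)OC[C@@H]1C(O)c1cc(OC)c(OCc2ccccc2)c(OC)c1 | intermediate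
15 | (1R,2S,5R,6S)-2-[4-(benzyloxy)-3,5-dimethoxyphenyl]-6-[3-methoxy-4-(triisopropylsilyloxy)phenyl]-3,7-dioxabicyclo[3.3.0]octane | COc1cc([C@H]2OC[C@H]3[C@@H]2CO[C@@H]3c2cc(OC)c(OCc3ccccc3)c(OC)c2)ccc1O[Si](C(C)C)(C(C)C)C(C)C | intermediate
16 | 2,6-dimethoxy-4-{(1R,2S,5R,6S)-6-[3-methoxy-4-(triisopropylsilyloxy)phenyl]-3,7-dioxabicyclo[3.3.0]octan-2-yl}phenol | COc1cc([C@H]2OC[C@H]3[C@@H]2CO[C@@H]3c2cc(OC)c(O)c(OC)c2)ccc1O[Si](C(C)C)(C(C)C)C(C)C | intermediate
17 | (S)-4-benzyl-3-(bromoacetyl)oxazolidin-2-one | O=C(CBr)N1[C@@H](Cc2ccccc2)COC1=O | starting material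
18 | (S)-4-benzyl-3-[(ArO)acetyl]oxazolidin-2-one, ArO = phenoxy group of 16 | COc1cc([C@H]2OC[C@H]3[C@@H]2CO[C@@H]3c2cc(OC)c(OCC(=O)N3[C@@H](Cc4ccccc4)COC3=O)c(OC)c2)ccc1O[Si](C(C)C)(C(C)C)C(C)C | intermediate
19 | 4-(tert-butyldimethylsilyloxy)-3-methoxybenzaldehyde | COc1cc(C=O)ccc1O[Si](C)(C)C(C)(C)C | starting material
20 | (S)-4-benzyl-3-{(2S,3R)-2-(ArO)-3-[4-(tert-butyldimethylsilyloxy)-3-methoxyphenyl]-3-hydroxypropanoyl}oxazolidin-2-one | COc1cc([C@H]2OC[C@H]3[C@@H]2CO[C@@H]3c2cc(OC)c(O[C@H](C(=O)N3[C@@H](Cc4ccccc4)COC3=O)[C@H](O)c3ccc(O[Si](C)(C)C(C)(C)C)c(OC)c3)c(OC)c2)ccc1O[Si](C(C)C)(C(C)C)C(C)C | intermediate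
21 | (1R,2R)-2-(ArO)-1-[4-(tert-butyldimethylsilyloxy)-3-methoxyphenyl]propane-1,3-diol (threo) | COc1cc([C@H]2OC[C@H]3[C@@H]2CO[C@@H]3c2cc(OC)c(O[C@H](CO)[C@H](O)c3ccc(O[Si](C)(C)C(C)(C)C)c(OC)c3)c(OC)c2)ccc1O[Si](C(C)C)(C(C)C)C(C)C | intermediate
22 | (1S,2R)-2-(ArO)-1-[4-(tert-butyldimethylsilyloxy)-3-methoxyphenyl]propane-1,3-diyl bis(4-nitrobenzoate) | COc1cc([C@H]2OC[C@H]3[C@@H]2CO[C@@H]3c2cc(OC)c(O[C@H](COC(=O)c3ccc(cc3)[N+](=O)[O-])[C@@H](OC(=O)c3ccc(cc3)[N+](=O)[O-])c3ccc(O[Si](C)(C)C(C)(C)C)c(OC)c3)c(OC)c2)ccc1O[Si](C(C)C)(C(C)C)C(C)C | intermediate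
23 | (1S,2R)-2-(ArO)-1-[4-(tert-butyldimethylsilyloxy)-3-methoxyphenyl]propane-1,3-diol (erythro) | COc1cc([C@H]2OC[C@H]3[C@@H]2CO[C@@H]3c2cc(OC)c(O[C@H](CO)[C@@H](O)c3ccc(O[Si](C)(C)C(C)(C)C)c(OC)c3)c(OC)c2)ccc1O[Si](C(C)C)(C(C)C)C(C)C | intermediate
24 | Hedyotol C | COc1cc([C@H]2OC[C@H]3[C@@H]2CO[C@@H]3c2cc(OC)c(O[C@H](CO)[C@@H](O)c3ccc(O)c(OC)c3)c(OC)c2)ccc1O | target

Total step count: 14. Longest linear sequence: 13 steps (steps 1–4 and 6–14; step 5 is a one-step side branch).

Steps most likely to fail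

Step 4 (proposed new method). The cyclopropane may fail to ionise with only one ester acceptor, or the cation may be diverted into capture by the ester oxygen followed by hydrolysis, or into oligomerisation. The fallback uses known chemistry, sets out from 4 and comes back at 9. Reduction of 4 with one equivalent of NaBH4 at 0 °C and acid-catalysed lactonisation (TsOH, toluene) should allow the lactone ester 6 to be isolated. 6 is a 2-arylcyclopropane-1,1-dicarbonyl compound of the kind that undergoes the Lewis-acid-catalysed (3+2) annulation of donor–acceptor cyclopropanes with aldehydes. With formaldehyde (paraformaldehyde, Sn(OTf)2, ClCH2CH2Cl) it should give ethyl (1R,5R,6S)-6-[3-methoxy-4-(triisopropylsilyloxy)phenyl]-2-oxo-3,7-dioxabicyclo[3.3.0]octane-1-carboxylate F1, the aryl-bearing centre settling on the convex face through the reversibly formed benzylic cation. Krapcho dealkoxycarbonylation (LiCl, wet DMSO, 140 °C) then removes the ester group and gives 9, the cis ring fusion being the only one the bicycle allows.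

Step 12. The activated, electron-rich benzylic alcohol may ionise instead of being displaced (loss of configuration), or elimination may compete with substitution. The fallback sets out from 21 and comes back at 23. MnO2 (CH2Cl2, rt) oxidises only the benzylic alcohol and should give (2R)-2-(ArO)-1-[4-(tert-butyldimethylsilyloxy)-3-methoxyphenyl]-3-hydroxypropan-1-one F2. Reduction under chelation control (Zn(BH4)2, Et2O, −20 °C) should give the erythro diol 23 directly, so that 22 and step 13 are bypassed.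

Step 7. Facial selectivity in the capture of the benzylic cation may be poor, or the acid may epimerise the benzylic ring centres by reversible ring opening. The fallback sets out from 9 and comes back at 16. DIBAL-H (CH2Cl2, −78 °C) reduces the lactone to the lactol (1R,5R,6S)-6-[3-methoxy-4-(triisopropylsilyloxy)phenyl]-3,7-dioxabicyclo[3.3.0]octan-2-ol F3 (anomer mixture). Friedel–Crafts C-arylation of the derived bicyclic oxocarbenium ion with 2,6-dimethoxyphenol (BF3·OEt2, CH2Cl2, −40 °C), para to the hydroxyl group and on the convex face, should give 16 directly, so that 11–15 and the hydrogenolysis are bypassed.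

Further compounds
F1 | step 4 | ethyl (1R,5R,6S)-6-[3-methoxy-4-(triisopropylsilyloxy)phenyl]-2-oxo-3,7-dioxabicyclo[3.3.0]octane-1-carboxylate | O=C1OC[C@H]2[C@]1(C(=O)OCC)CO[C@@H]2c1ccc(O[Si](C(C)C)(C(C)C)C(C)C)c(OC)c1
F2 | step 12 | (2R)-2-(ArO)-1-[4-(tert-butyldimethylsilyloxy)-3-methoxyphenyl]-3-hydroxypropan-1-one | COc1cc([C@H]2OC[C@H]3[C@@H]2CO[C@@H]3c2cc(OC)c(O[C@H](CO)C(=O)c3ccc(O[Si](C)(C)C(C)(C)C)c(OC)c3)c(OC)c2)ccc1O[Si](C(C)C)(C(C)C)C(C)C
F3 | step 7 | (1R,5R,6S)-6-[3-methoxy-4-(triisopropylsilyloxy)phenyl]-3,7-dioxabicyclo[3.3.0]octan-2-ol, anomer mixture | OC1OC[C@H]2[C@@H]1CO[C@@H]2c1ccc(O[Si](C(C)C)(C(C)C)C(C)C)c(OC)c1
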